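**Retrosynthetic overview**

Labels: quinolone A is fused through C3/C4 to the central dihydropyran (ring C); quinolone B is fused to the gem-dimethylpyran (ring D); Ca = O–CH, Cb = ring-fusion CH, Cc = CH carrying the 2-hydroxy-2-methylpropyl chain.
Ring C (O–C4(A)=C3(A)–Cc–Cb–Ca) is cut at the aryl ether bond O–C4(A) and at C3(A)–Cc, which leads back to 4-chloroquinolone 7 and allylic alcohol 18, in which ring D already exists and Cb=Cc is an exocyclic alkene.
Enabling feature: in ring C the oxygen sits on C4 of quinolone A and C3 of that quinolone carries Cc, three atoms from O (O–Ca–Cb–Cc), the retron of an aromatic Claisen shift of a 4-allyloxy-2-quinolone. Ca is also C4 of ring D and benzylic to quinolone B, so the Ca–O bond broken by the shift re-forms by acid-mediated capture of a stabilised cation.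
Alcohol 18 comes from dione 10 (ring D by C3-acylation/oxa-Michael on 4-hydroxyquinolone 6) through aldol condensation with aldehyde 13 and CBS reduction; 6 serves both halves (7 by POCl3). Ring order: pyridone rings, then ring D, then ring C last.
Stereochemistry: Ca carbinol by reagent control, Cc by [3,3] chirality transfer, Ca and Cb re-set under thermodynamic control.

Key step: step 11

Remark on the chemistry (assumption): the enone from step 9 is taken to be the thermodynamic Z isomer (side chain cis to the C4 carbonyl carbon), because the E isomer would press the CH2 group against the gem-dimethyl carbon.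

**Step 1**
Reactants: 1 2,3-dimethoxyaniline
Product: 3 2,3-dimethoxy-N-methylaniline, via N-(methoxymethyl)aniline 2 (not isolated)
Conditions: (CH2O)n, NaOMe, MeOH, 65 °C; then NaBH4, 65 °C
Reagents that add atoms: formaldehyde (from paraformaldehyde), C=O
Why: Reductive mono-N-methylation, in which the aniline condenses with formaldehyde in NaOMe/MeOH to the N-(methoxymethyl) adduct 2 and NaBH4 reduces it through the iminium to the secondary amine without over-alkylation.

**Step 2**
Reactants: 3 2,3-dimethoxy-N-methylaniline; 4 Meldrum's acid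
Product: 5 3-[(2,3-dimethoxyphenyl)(methyl)amino]-3-oxopropanoic acid
Conditions: PhMe, 110 °C
Reagents that add atoms: none
Why: Aminolysis of Meldrum's acid, in which the secondary aniline opens the activated cyclic diester and acetone is lost to leave the malonic acid monoamide.

**Step 3**
Reactants: 5 3-[(2,3-dimethoxyphenyl)(methyl)amino]-3-oxopropanoic acid
Product: 6 4-hydroxy-7,8-dimethoxy-1-methylquinolin-2(1H)-one
Conditions: P2O5/MeSO3H (1:10 w/w), 70 °C
Reagents that add atoms: none
Why: Intramolecular Friedel–Crafts acylation (cyclodehydration of a malonanilic acid) at the only free ortho position, which is para to a methoxy group, should give the 4-hydroxy-2-quinolone.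

**Step 4**
Reactants: 6 4-hydroxy-7,8-dimethoxy-1-methylquinolin-2(1H)-one
Product: 7 4-chloro-7,8-dimethoxy-1-methylquinolin-2(1H)-one
Conditions: POCl3, 90 °C
Reagents that add atoms: phosphoryl chloride, O=P(Cl)(Cl)Cl
Why: Deoxychlorination of the vinylogous acid through its dichlorophosphate (addition–elimination by chloride), with the N-methyl group blocking chlorination at C2.

**Step 5**
Reactants: 6 4-hydroxy-7,8-dimethoxy-1-methylquinolin-2(1H)-one; 8 3-methylbut-2-enoic acid
Product: 10 7,8-dimethoxy-2,2,6-trimethyl-2,3-dihydro-4H-pyrano[3,2-c]quinoline-4,5(6H)-dione, via 3-acylquinolone 9 (not isolated)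
Conditions: P2O5/MeSO3H (1:10 w/w), 70 °C
Reagents that add atoms: none
Why: Chromanone-type annulation, in which Friedel–Crafts C-acylation of the nucleophilic C3 by the mixed anhydride of the acid gives enone 9 and its 4-OH then adds to the β,β-dimethyl enone (acid-catalysed oxa-Michael) to close ring D.

**Step 6**
Reactants: 11 ethyl 3-hydroxy-3-methylbutanoate
Product: 12 ethyl 3-[(tert-butyldimethylsilyl)oxy]-3-methylbutanoate
Conditions: t-BuMe2SiOTf, 2,6-lutidine, CH2Cl2, 0 → 23 °C
Reagents that add atoms: tert-butyldimethylsilyl trifluoromethanesulfonate, CC(C)(C)[Si](C)(C)OS(=O)(=O)C(F)(F)F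
Why: Silylation of a hindered tertiary alcohol with the silyl triflate and a non-nucleophilic base.

**Step 7**
Reactants: 12 ethyl 3-[(tert-butyldimethylsilyl)oxy]-3-methylbutanoate
Product: 13 3-[(tert-butyldimethylsilyl)oxy]-3-methylbutanal
Conditions: i-Bu2AlH, CH2Cl2, −78 °C; MeOH, then aq. KNaC4H4O6
Reagents that add atoms: none
Why: Partial reduction of the ester at low temperature, where the tetrahedral aluminium hemiacetal survives until work-up and then releases the aldehyde.

**Step 8**
Reactants: 10 7,8-dimethoxy-2,2,6-trimethyl-2,3-dihydro-4H-pyrano[3,2-c]quinoline-4,5(6H)-dione; 13 3-[(tert-butyldimethylsilyl)oxy]-3-methylbutanal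
Product: 15 3-{3-[(tert-butyldimethylsilyl)oxy]-1-hydroxy-3-methylbutyl}-7,8-dimethoxy-2,2,6-trimethyl-2,3-dihydro-4H-pyrano[3,2-c]quinoline-4,5(6H)-dione (mixture of diastereomers), via boron enolate 14 (not isolated)
Conditions: n-Bu2BOTf, i-Pr2NEt, CH2Cl2, −78 °C; then 13, −78 → 0 °C; pH 7 buffer, MeOH, H2O2
Reagents that add atoms: none
Why: Boron-mediated aldol addition, in which soft enolisation gives the covalent boron enolate 14 at the only enolisable carbon (avoiding a free enolate that could expel the ring oxygen by retro-oxa-Michael) and this adds to the unhindered aldehyde; both new centres disappear in step 9.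

**Step 9**
Reactants: 15 aldol adduct
Product: 17 (3Z)-3-{3-[(tert-butyldimethylsilyl)oxy]-3-methylbutylidene}-7,8-dimethoxy-2,2,6-trimethyl-2,3-dihydro-4H-pyrano[3,2-c]quinoline-4,5(6H)-dione, via mesylate 16 (not isolated)
Conditions: MeSO2Cl, Et3N, CH2Cl2, 0 °C; then DBU, 23 °C
Reagents that add atoms: none
Why: Mesylation and E1cB elimination complete the aldol condensation, and the enone should settle as the Z isomer because the E isomer forces the side chain against the gem-dimethyl carbon (a cis tert-alkyl/alkyl alkene).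

**Step 10**
Reactants: 17 (3Z)-enone
Product: 18 (3E,4R)-3-{3-[(tert-butyldimethylsilyl)oxy]-3-methylbutylidene}-4-hydroxy-7,8-dimethoxy-2,2,6-trimethyl-3,4-dihydro-2H-pyrano[3,2-c]quinolin-5(6H)-one
Conditions: enantiopure 1-methyl-3,3-diphenyltetrahydro-1H,3H-pyrrolo[1,2-c][1,3,2]oxazaborole (0.2 equiv) of the sense that gives the (4R) alcohol, catecholborane, PhMe, −78 °C
Reagents that add atoms: none
Why: Corey–Bakshi–Shibata reduction, known to reduce α-alkylidene ketones in the 1,2-sense: the boron should bind the carbonyl lone pair on the quinolone side because the cis CH2 group shields the other one, so the alkylidene flank acts as the large group and the chosen catalyst enantiomer should deliver hydride to give the (R) carbinol.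

**Step 11**
Reactants: 18 (3E,4R)-allylic alcohol; 7 4-chloro-7,8-dimethoxy-1-methylquinolin-2(1H)-one
Product: 22 tert-butyldimethylsilyl ether of 23 (silyl group on the tertiary oxygen; configuration as in 23), via potassium alkoxide 19 (not isolated), via aryl allyl ether 20 (not isolated), via 3-allyl-4-hydroxyquinolone 21 (not isolated)
Conditions: KH, 18-crown-6, THF, 0 °C; 7, 0 → 40 °C; then PhMe, 100 °C; then (±)-camphor-10-sulfonic acid (0.2 equiv), 23 °C
Reagents that add atoms: none
Why: The potassium alkoxide 19 adds to C4 of the β-chloro-enamide 7 and expels chloride (addition–elimination SNAr, the known route to 4-alkoxy-2-quinolones), which makes the aryl O–C4 bond of quinolone A in ether 20. On heating, 20 undergoes the aromatic Claisen rearrangement known for 4-allyloxy-2-quinolones, a concerted [3,3] shift in which the Ca–O bond stands pseudo-axial on ring D and C3 of quinolone A bonds to Cc on the alkene face that the oxygen leaves, so the (R) carbinol and the E alkene are translated suprafacially into the (S) centre at Cc of 21 whether the transition state is chair or boat. Tautomerisation returns the 4-hydroxyquinolone, and the acid then protonates Cb of the new chromene-type double bond to give a Ca cation stabilised by quinolone B, which the 4-OH captures in a 6-endo-trig Markovnikov hydroalkoxylation (the known acid cyclisation of 3-allyl-4-hydroxyquinolones) that restores the O–Ca bond and closes ring C. Protonation and capture are reversible under the acid, so Ca and Cb settle under thermodynamic control exerted by Cc: cis fusion of rings C and D with the side chain pseudo-axial and anti to the Cb–CMe2 bond is the one arrangement that keeps both the side chain and the ring oxygen out of the plane of the neighbouring lactam carbonyls. The selectivities needed are C3 attack (the only ortho position), the concerted shift outrunning heterolysis of the doubly activated Ca–O bond (hence a neutral, non-polar medium during heating and acid only afterwards), and diastereocontrol in the closure, secured by the peri interactions just named. In the balance only the O–C4 and C3–Cc bonds are new and chloride is the only atom lost.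

**Step 12**
Reactants: 22 silyl ether of the target
Product: 23 CNP0160874.2
Conditions: Bu4NF, THF, 50 °C
Reagents that add atoms: none
Why: Fluoride-induced cleavage of the tertiary silyl ether, driven by the Si–F bond, under non-acidic conditions that should leave the benzylic ether at Ca untouched.

**Compound list**

1 | 2,3-dimethoxyaniline | Nc1cccc(OC)c1OC | starting material
2 | 2,3-dimethoxy-N-(methoxymethyl)aniline | COCNc1cccc(OC)c1OC | intermediate (not isolated)
3 | 2,3-dimethoxy-N-methylaniline | CNc1cccc(OC)c1OC | intermediate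
4 | Meldrum's acid (2,2-dimethyl-1,3-dioxane-4,6-dione) | CC1(C)OC(=O)CC(=O)O1 | starting material
5 | 3-[(2,3-dimethoxyphenyl)(methyl)amino]-3-oxopropanoic acid | CN(C(=O)CC(=O)O)c1cccc(OC)c1OC | intermediate
6 | 4-hydroxy-7,8-dimethoxy-1-methylquinolin-2(1H)-one | COc1ccc2c(O)cc(=O)n(C)c2c1OC | intermediate
7 | 4-chloro-7,8-dimethoxy-1-methylquinolin-2(1H)-one | COc1ccc2c(Cl)cc(=O)n(C)c2c1OC | intermediate
8 | 3-methylbut-2-enoic acid | CC(C)=CC(=O)O | starting material
9 | 4-hydroxy-7,8-dimethoxy-1-methyl-3-(3-methylbut-2-enoyl)quinolin-2(1H)-one | COc1ccc2c(O)c(C(=O)C=C(C)C)c(=O)n(C)c2c1OC | intermediate (not isolated)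
10 | 7,8-dimethoxy-2,2,6-trimethyl-2,3-dihydro-4H-pyrano[3,2-c]quinoline-4,5(6H)-dione | O=C1CC(C)(C)Oc2c1c(=O)n(C)c1c(OC)c(OC)ccc21 | intermediate
11 | ethyl 3-hydroxy-3-methylbutanoate | CCOC(=O)CC(C)(C)O | starting material
12 | ethyl 3-[(tert-butyldimethylsilyl)oxy]-3-methylbutanoate | CCOC(=O)CC(C)(C)O[Si](C)(C)C(C)(C)C | intermediate
13 | 3-[(tert-butyldimethylsilyl)oxy]-3-methylbutanal | O=CCC(C)(C)O[Si](C)(C)C(C)(C)C | intermediate
14 | dibutylboron enolate of 10 (4-[(dibutylboranyl)oxy]-2H-pyrano[3,2-c]quinolin-5-one) | CCCCB(CCCC)OC1=CC(C)(C)Oc2c1c(=O)n(C)c1c(OC)c(OC)ccc21 | intermediate (not isolated)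
15 | 3-{3-[(tert-butyldimethylsilyl)oxy]-1-hydroxy-3-methylbutyl}-7,8-dimethoxy-2,2,6-trimethyl-2,3-dihydro-4H-pyrano[3,2-c]quinoline-4,5(6H)-dione, mixture of diastereomers | O=C1C(C(O)CC(C)(C)O[Si](C)(C)C(C)(C)C)C(C)(C)Oc2c1c(=O)n(C)c1c(OC)c(OC)ccc21 | intermediate
16 | methanesulfonate of 15 at the secondary hydroxyl, mixture of diastereomers | O=C1C(C(OS(C)(=O)=O)CC(C)(C)O[Si](C)(C)C(C)(C)C)C(C)(C)Oc2c1c(=O)n(C)c1c(OC)c(OC)ccc21 | intermediate (not isolated)
17 | (3Z)-3-{3-[(tert-butyldimethylsilyl)oxy]-3-methylbutylidene}-7,8-dimethoxy-2,2,6-trimethyl-2,3-dihydro-4H-pyrano[3,2-c]quinoline-4,5(6H)-dione | O=C1/C(=C\CC(C)(C)O[Si](C)(C)C(C)(C)C)C(C)(C)Oc2c1c(=O)n(C)c1c(OC)c(OC)ccc21 | intermediate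
18 | (3E,4R)-3-{3-[(tert-butyldimethylsilyl)oxy]-3-methylbutylidene}-4-hydroxy-7,8-dimethoxy-2,2,6-trimethyl-3,4-dihydro-2H-pyrano[3,2-c]quinolin-5(6H)-one | O[C@@H]1/C(=C\CC(C)(C)O[Si](C)(C)C(C)(C)C)C(C)(C)Oc2c1c(=O)n(C)c1c(OC)c(OC)ccc21 | intermediate
19 | potassium alkoxide of 18 | [K+].[O-][C@@H]1/C(=C\CC(C)(C)O[Si](C)(C)C(C)(C)C)C(C)(C)Oc2c1c(=O)n(C)c1c(OC)c(OC)ccc21 | intermediate (not isolated)
20 | 4-{[(3E,4R)-3-{3-[(tert-butyldimethylsilyl)oxy]-3-methylbutylidene}-7,8-dimethoxy-2,2,6-trimethyl-5-oxo-3,4,5,6-tetrahydro-2H-pyrano[3,2-c]quinolin-4-yl]oxy}-7,8-dimethoxy-1-methylquinolin-2(1H)-one | COc1ccc2c(O[C@@H]3/C(=C\CC(C)(C)O[Si](C)(C)C(C)(C)C)C(C)(C)Oc4c3c(=O)n(C)c3c(OC)c(OC)ccc43)cc(=O)n(C)c2c1OC | intermediate (not isolated)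
21 | 3-[(1S)-3-[(tert-butyldimethylsilyl)oxy]-1-(7,8-dimethoxy-2,2,6-trimethyl-5-oxo-5,6-dihydro-2H-pyrano[3,2-c]quinolin-3-yl)-3-methylbutyl]-4-hydroxy-7,8-dimethoxy-1-methylquinolin-2(1H)-one | COc1ccc2c(O)c([C@@H](CC(C)(C)O[Si](C)(C)C(C)(C)C)C3=Cc4c(c5ccc(OC)c(OC)c5n(C)c4=O)OC3(C)C)c(=O)n(C)c2c1OC | intermediate (not isolated)
22 | tert-butyldimethylsilyl ether of 23 at the tertiary hydroxyl; Ca (R), Cb (S), Cc (S) | COc1ccc2c3c(c(=O)n(C)c2c1OC)[C@@H](CC(C)(C)O[Si](C)(C)C(C)(C)C)[C@H]1[C@@H](O3)c2c(c3ccc(OC)c(OC)c3n(C)c2=O)OC1(C)C | intermediate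
23 | CNP0160874.2: cis-fused bis(pyrano[3,2-c]quinolinone) with Ca (O–CH) R, Cb (ring fusion) S and Cc (CH bearing the 2-hydroxy-2-methylpropyl group) S | COc1ccc2c3c(c(=O)n(C)c2c1OC)[C@@H](CC(C)(C)O)[C@H]1[C@@H](O3)c2c(c3ccc(OC)c(OC)c3n(C)c2=O)OC1(C)C | target

**Summary and risks**

Total step count: 12. Longest linear sequence: 9 steps (1, 2, 3, 5, 8, 9, 10, 11, 12).

Steps most likely to fail:

Step 11. The hindered alkoxide may substitute slowly, so that base-mediated isomerisation of the allylic alkoxide competes. The doubly activated Ca–O bond of the ether may ionise before the concerted shift, which would erode the chirality transfer or lead to elimination. The closure may also stall at a kinetic ring-fusion diastereomer. The fallback sets out from 18 and acid 5 and builds quinolone A after a low-temperature rearrangement. Esterification (N,N'-dicyclohexylcarbodiimide, 4-(dimethylamino)pyridine) should give the allyl malonamate F1. LiN(SiMe3)2/Me3SiCl at −78 °C converts it into the silyl ketene acetal F2, which should undergo the Ireland–Claisen rearrangement on warming and give, after aqueous work-up, the malonamic acid F3 with Cc set by the same suprafacial 1,3-transfer. Friedel–Crafts cyclodehydration of F3 as in step 3 (or through its acid chloride with a mild Lewis acid to spare the silyl ether) should give 21, which is closed with the sulfonic acid as in step 11. The fallback comes back to the route at 22.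

Step 10. Facial discrimination may be poor, because both ketone flanks are sp2 carbons and the lactam oxygen competes for boron; conjugate reduction is a further risk. The fallback sets out from 17. Luche reduction (NaBH4, CeCl3·7H2O, MeOH) should give the racemic allylic alcohol F4. Acylative kinetic resolution (isobutyric anhydride, 2-phenyl-2,3-dihydroimidazo[2,1-b][1,3]benzothiazole in the enantiomer that acylates the (S)-alcohol) should convert the unwanted enantiomer into the (S)-isobutyrate F5 and leave 18, where the fallback rejoins the route. F5 can be saponified (K2CO3, MeOH) and reoxidised (MnO2) to 17 for recycling.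

Step 9. Elimination and equilibration may deliver the other alkene geometry (side chain cis to the gem-dimethyl carbon) or a mixture that does not converge. The fallback sets out from 15 and uses the other isomer instead of fighting it. Elimination of mesylate 16 then gives the E-enone F6, and reduction with the oxazaborolidine enantiomer that delivers the (S) carbinol should give the (S,Z)-alcohol F7. Under the conditions of step 11 its potassium alkoxide F8 and 7 should give the aryl allyl ether F9, in which carbinol configuration and alkene geometry are both inverted relative to 20, so the suprafacial shift should again give 21. The fallback comes back to the route at 22.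

**Further compounds**

F1 | step 11 | (3E,4R)-3-{3-[(tert-butyldimethylsilyl)oxy]-3-methylbutylidene}-7,8-dimethoxy-2,2,6-trimethyl-5-oxo-3,4,5,6-tetrahydro-2H-pyrano[3,2-c]quinolin-4-yl 3-[(2,3-dimethoxyphenyl)(methyl)amino]-3-oxopropanoate | COc1cccc(N(C)C(=O)CC(=O)O[C@@H]2/C(=C\CC(C)(C)O[Si](C)(C)C(C)(C)C)C(C)(C)Oc3c2c(=O)n(C)c2c(OC)c(OC)ccc32)c1OC
F2 | step 11 | trimethylsilyl ketene acetal of F1 (ketene acetal geometry undefined) | COc1cccc(N(C)C(=O)C=C(O[Si](C)(C)C)O[C@@H]2/C(=C\CC(C)(C)O[Si](C)(C)C(C)(C)C)C(C)(C)Oc3c2c(=O)n(C)c2c(OC)c(OC)ccc32)c1OC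
F3 | step 11 | 2-{[(2,3-dimethoxyphenyl)(methyl)amino]carbonyl}-5-[(tert-butyldimethylsilyl)oxy]-3-(7,8-dimethoxy-2,2,6-trimethyl-5-oxo-5,6-dihydro-2H-pyrano[3,2-c]quinolin-3-yl)-5-methylhexanoic acid, C3 with the spatial sense of Cc in 21, epimeric at C2 | COc1cccc(N(C)C(=O)C(C(=O)O)[C@@H](CC(C)(C)O[Si](C)(C)C(C)(C)C)C2=Cc3c(c4ccc(OC)c(OC)c4n(C)c3=O)OC2(C)C)c1OC
F4 | step 10 | racemic (3E)-3-{3-[(tert-butyldimethylsilyl)oxy]-3-methylbutylidene}-4-hydroxy-7,8-dimethoxy-2,2,6-trimethyl-3,4-dihydro-2H-pyrano[3,2-c]quinolin-5(6H)-one | OC1/C(=C\CC(C)(C)O[Si](C)(C)C(C)(C)C)C(C)(C)Oc2c1c(=O)n(C)c1c(OC)c(OC)ccc21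
F5 | step 10 | (3E,4S)-3-{3-[(tert-butyldimethylsilyl)oxy]-3-methylbutylidene}-7,8-dimethoxy-2,2,6-trimethyl-5-oxo-3,4,5,6-tetrahydro-2H-pyrano[3,2-c]quinolin-4-yl 2-methylpropanoate | CC(C)C(=O)O[C@H]1/C(=C\CC(C)(C)O[Si](C)(C)C(C)(C)C)C(C)(C)Oc2c1c(=O)n(C)c1c(OC)c(OC)ccc21
F6 | step 9 | (3E)-3-{3-[(tert-butyldimethylsilyl)oxy]-3-methylbutylidene}-7,8-dimethoxy-2,2,6-trimethyl-2,3-dihydro-4H-pyrano[3,2-c]quinoline-4,5(6H)-dione | O=C1/C(=C/CC(C)(C)O[Si](C)(C)C(C)(C)C)C(C)(C)Oc2c1c(=O)n(C)c1c(OC)c(OC)ccc21
F7 | step 9 | (3Z,4S)-3-{3-[(tert-butyldimethylsilyl)oxy]-3-methylbutylidene}-4-hydroxy-7,8-dimethoxy-2,2,6-trimethyl-3,4-dihydro-2H-pyrano[3,2-c]quinolin-5(6H)-one | O[C@H]1/C(=C/CC(C)(C)O[Si](C)(C)C(C)(C)C)C(C)(C)Oc2c1c(=O)n(C)c1c(OC)c(OC)ccc21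
F8 | step 9 | potassium alkoxide of F7 | [K+].[O-][C@H]1/C(=C/CC(C)(C)O[Si](C)(C)C(C)(C)C)C(C)(C)Oc2c1c(=O)n(C)c1c(OC)c(OC)ccc21
F9 | step 9 | 4-{[(3Z,4S)-3-{3-[(tert-butyldimethylsilyl)oxy]-3-methylbutylidene}-7,8-dimethoxy-2,2,6-trimethyl-5-oxo-3,4,5,6-tetrahydro-2H-pyrano[3,2-c]quinolin-4-yl]oxy}-7,8-dimethoxy-1-methylquinolin-2(1H)-one | COc1ccc2c(O[C@H]3/C(=C/CC(C)(C)O[Si](C)(C)C(C)(C)C)C(C)(C)Oc4c3c(=O)n(C)c3c(OC)c(OC)ccc43)cc(=O)n(C)c2c1OC
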